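A small charge of acid, 0.0150 M, met 0.15 M of substrate in this flask, and I reckoned the free proton as that charge plus a correction from the weak acid, whose constant of 7.9 × 10⁻⁵ M lies far below the charge of acid.

substrate 0.15 M (fed, over 2.5 s); acid 0.0150 M; time 80 s

- part of the substrate that has reacted at 80 s
- pH of the solution at 80 s

    substrate + acid → weak acid + acid + target (k1 = 1.86 /M/s)
    weak acid ⇌ conjugate base + acid, settled at all times (K2 = 7.9 × 10⁻⁵ M)
    substrate → weak acid + target (k3 = 1.63 × 10⁻⁴ /s)
    crystals ⇌ weak acid, rate k4*(cs4 - [weak acid]) while solid is left; crystals form when [weak acid] > cs4 (cs4 = 0.061 M, k4 = 4.23 /s)
    target ⇌ isomer of the product (K5 = 2.60, k5 = 0.0438 /s)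

- acid is the free proton; pH is minus the decimal logarithm of its molar concentration
- for weak acid the crystals are counted in
- as a solid, counted per litre of solution: crystals
- run time (flask): 80 s

I climbed the time scales from the fastest. The balance of weak acid with its conjugate base was kept at once. Crystals responded in about 0.236 s, and the substrate charge could yield more weak acid than the solubility of 0.061 M, so I expected dissolved weak acid to stop near that solubility. The feed took 2.5 s, much shorter than the 80 s run, so I let the substrate start at the middle of its feed. Target and isomer of the product relaxed in 11.4 s, but that pair consumes neither substrate nor acid.

Next came the catalysed step, with a substrate half-life of 25 s. The uncatalysed step was far slower, at 71 min. The catalysed step returns its acid, so I computed just the correction: x, the free proton from weak acid at solubility, was 3.21 × 10⁻⁴ M, which made the acid h equal to 0.0153 M. I applied this over the whole run, which overstated it while weak acid was still rising.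

I carried one quantity, the catalytic clock κ, the pseudo-first-order constant of substrate loss: the catalysed constant times h, plus the uncatalysed constant. It came to 0.0287 /s. My reckoning gave 89.5% reacted and pH 1.81.

The forecast, with the words “The proton acts as a catalyst”, gave 89.5% and pH 1.815.

The simulation gave 89.5% reacted and pH 1.81 for this flask. At 80.0 s, the substrate half-life in this flask was 24 s by the catalysed step, much shorter than the 71 min by the uncatalysed one, and the rates stood at a ratio of 170. The half-life from κ, 24.2 s, lay close to that catalysed value. For the neighbour flask charged with 0.0090 M of acid, the correction became 5.35 × 10⁻⁴ M and κ became 0.0179 /s, which gave 75.6% reacted; that neighbour flask reached 75.2%.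

The numbers of this flask were set for the occasion; the result is computed.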